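**Retrosynthetic overview**

1. The strategy rests on the resorcinol B ring: C1' is bonded to C2 of the chromone and the hydroxyls sit at C2' (ortho) and C4' (para). A 1-methoxy-1,3-bis(silyloxy)butadiene leaves exactly this pattern on an alkyne, so the B ring is cut at C1'–C2' and C5'–C6' to 2-ethynylchromone 10 and diene 13.
2. The ethynyl carbon comes from one-carbon homologation of the 2-carbaldehyde 9, which is made from the chromone-2-carboxylate 7 by reduction and re-oxidation.
3. The pyranone C ring is cut at C2–C3 (Claisen condensation with diethyl oxalate) and O1–C2 (cyclodehydration) to the side-chain-prenylated aryl ketone 4, itself from enolate alkylation of the bis-MOM ether 2.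
4. Ring order: A ring bought in 1, C ring in step 3, B ring last in step 9. The chelated 5-OH is carried free after step 3, so the benzannulation gives the target itself and no deprotection follows.

Key step: step 9

Remark: the target has no stereocentre, so no asymmetric step is needed; ketone 1 is assumed to be purchased as the 4-O-methyl ether of phloroacetophenone.

**Route**

Step 1
Reactants: 1 1-(2,6-dihydroxy-4-methoxyphenyl)ethan-1-one
Product: 2 1-[4-methoxy-2,6-bis(methoxymethoxy)phenyl]ethan-1-one
Conditions: NaH (2.2 equiv), MOMCl (2.4 equiv), DMF, 0 °C → rt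
Reagents that add atoms: chloromethyl methyl ether, COCCl
Why: Williamson-type O-alkylation of both phenoxides; NaH is used because the hydroxyls are hydrogen-bonded to the ketone, and capping both leaves the methyl ketone as the only acidic site for step 2.

Step 2
Reactants: 2 1-[4-methoxy-2,6-bis(methoxymethoxy)phenyl]ethan-1-one; 3 prenyl bromide (1-bromo-3-methylbut-2-ene)
Product: 4 1-[4-methoxy-2,6-bis(methoxymethoxy)phenyl]-5-methylhex-4-en-1-one
Conditions: LDA (1.05 equiv), THF, −78 °C; then 3 (0.95 equiv), −78 → 0 °C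
Reagents that add atoms: none
Why: Kinetic lithium enolate alkylation, SN2 at the primary carbon of the allylic bromide; the bromide is limiting and the addition is cold to hold back proton exchange and double alkylation.

Step 3
Reactants: 4 1-[4-methoxy-2,6-bis(methoxymethoxy)phenyl]-5-methylhex-4-en-1-one; 5 diethyl oxalate
Product: 7 ethyl 5-hydroxy-7-methoxy-3-(3-methylbut-2-en-1-yl)-4-oxo-4H-chromene-2-carboxylate, via diketo ester 6 (not isolated)
Conditions: LiHMDS (1.1 equiv), THF, −78 °C; 5 (1.5 equiv), → rt; then 3 M aq HCl, EtOH, 60 °C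
Reagents that add atoms: none
Why: Crossed Claisen condensation with the non-enolisable oxalate gives the 2,4-dioxo ester; aqueous acid then cleaves both MOM acetals, and one of the two equivalent phenols adds to the α-keto ester carbonyl and dehydrates to the pyranone (classical chromone-2-carboxylate synthesis), leaving the other as the chelated 5-OH.

Step 4
Reactants: 7 ethyl 5-hydroxy-7-methoxy-3-(3-methylbut-2-en-1-yl)-4-oxo-4H-chromene-2-carboxylate
Product: 8 5-hydroxy-2-(hydroxymethyl)-7-methoxy-3-(3-methylbut-2-en-1-yl)-4H-chromen-4-one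
Conditions: NaBH4, EtOH–THF, 0 °C
Reagents that add atoms: none
Why: Chemoselective borohydride reduction of the activated 2-carboxylate, which behaves like an α-oxygenated acrylate, while the C4 carbonyl is a vinylogous ester further deactivated by the 5-OH chelate; this is the known behaviour of chromone-2-carboxylates.

Step 5
Reactants: 8 5-hydroxy-2-(hydroxymethyl)-7-methoxy-3-(3-methylbut-2-en-1-yl)-4H-chromen-4-one
Product: 9 5-hydroxy-7-methoxy-3-(3-methylbut-2-en-1-yl)-4-oxo-4H-chromene-2-carbaldehyde
Conditions: activated MnO2 (excess), CH2Cl2, rt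
Reagents that add atoms: none
Why: MnO2 oxidation of an allylic-type primary alcohol on the pyranone C2=C3 to the aldehyde, which should leave the chelated phenol and the prenyl group untouched.

Step 6
Reactants: 9 5-hydroxy-7-methoxy-3-(3-methylbut-2-en-1-yl)-4-oxo-4H-chromene-2-carbaldehyde
Product: 10 2-ethynyl-5-hydroxy-7-methoxy-3-(3-methylbut-2-en-1-yl)-4H-chromen-4-one
Conditions: dimethyl (1-diazo-2-oxopropyl)phosphonate (1.3 equiv), K2CO3 (3 equiv), MeOH–THF, 0 °C → rt; aq NH4Cl work-up
Reagents that add atoms: dimethyl (1-diazo-2-oxopropyl)phosphonate, CC(=O)C(=[N+]=[N-])P(=O)(OC)OC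
Why: Ohira–Bestmann (Seyferth–Gilbert) homologation: the diazomethylphosphonate anion olefinates the non-enolisable aldehyde, and loss of N2 with 1,2-H shift in the alkylidene carbene gives the terminal alkyne; under carbonate the substrate is its 5-phenoxide, which damps the electrophilicity of the pyranone and the new alkyne toward methoxide.

Step 7
Reactants: 11 methyl acetoacetate
Product: 12 methyl 3-[(trimethylsilyl)oxy]but-2-enoate (E/Z mixture, geometry immaterial)
Conditions: TMSCl, Et3N, hexane, rt
Reagents that add atoms: chlorotrimethylsilane, C[Si](C)(C)Cl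
Why: O-silylation of the enol of the β-keto ester (silyl enol ether formation).

Step 8
Reactants: 12 methyl 3-[(trimethylsilyl)oxy]but-2-enoate
Product: 13 1-methoxy-1,3-bis[(trimethylsilyl)oxy]buta-1,3-diene (ketene acetal geometry immaterial)
Conditions: LDA, THF, −78 °C; TMSCl, −78 → 0 °C; used freshly
Reagents that add atoms: chlorotrimethylsilane, C[Si](C)(C)Cl
Why: γ-Deprotonation of the silyloxy crotonate gives the dienolate, which is O-silylated to the bis(silyloxy) ketene acetal diene (Chan's diene).

Step 9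
Reactants: 10 2-ethynyl-5-hydroxy-7-methoxy-3-(3-methylbut-2-en-1-yl)-4H-chromen-4-one; 13 1-methoxy-1,3-bis[(trimethylsilyl)oxy]buta-1,3-diene
Product: 16 2-(2,4-dihydroxyphenyl)-5-hydroxy-7-methoxy-3-(3-methylbut-2-en-1-yl)-4H-chromen-4-one, via cyclohexadiene cycloadduct 14 (not isolated), via 4'-O-trimethylsilyl phenol 15 (not isolated)
Conditions: 13 (3 equiv), toluene, 90 °C, sealed tube; then 1 M aq HCl, THF, 0 °C → rt
Reagents that add atoms: none
Why: Proposed new method: the ethynyl group of 10 is a vinylogous ynone (C≡C–C2=C3–C4=O, the carbonyl further polarised by the 5-OH hydrogen bond), so its terminal carbon carries the large LUMO coefficient and bonds to the nucleophilic CH2 terminus of 13 (C5'–C6') while the ketene acetal carbon bonds to the internal alkyne carbon (C1'–C2'), in a concerted asynchronous [4+2] or its Mukaiyama–Michael/ring-closure equivalent, to give 1,4-cyclohexadiene 14. The closest known reaction is the Diels–Alder/aromatisation of 1,1-dioxygenated 3-silyloxybutadienes with acetylenic esters and ketones to resorcinols; what is new is an alkyne activated only through an intervening pyranone C=C. The six-membered B ring closes by intermolecular [4+2] (if stepwise, by six-membered closure of the allenyl enolate onto the silyloxy-stabilised cation). At C2' of 14 the mixed methyl silyl ketal collapses with loss of MeOSiMe3 to a ketone that enolises into the aromatic ring, so C2' ends as a free OH (15), and dilute acid frees the 4'-OH; no stereocentre remains. The step needs the 2',4'- and not the 3',5'-regiochemistry, which the matched polarisation of diene and alkyne secures, and attack at the alkyne rather than at the pyranone, which the fully substituted C2 and the prenylated C3 secure. The chelated 5-OH is left free, as peri-hydroxyls are in ketene acetal additions to hydroxyquinones, and the excess of 13 covers any silyl transfer to it, which the work-up reverses.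

**Compound list**

1 | 1-(2,6-dihydroxy-4-methoxyphenyl)ethan-1-one | CC(=O)c1c(O)cc(OC)cc1O | starting material
2 | 1-[4-methoxy-2,6-bis(methoxymethoxy)phenyl]ethan-1-one | CC(=O)c1c(OCOC)cc(OC)cc1OCOC | intermediate
3 | prenyl bromide (1-bromo-3-methylbut-2-ene) | CC(C)=CCBr | starting material
4 | 1-[4-methoxy-2,6-bis(methoxymethoxy)phenyl]-5-methylhex-4-en-1-one | COCOc1cc(OC)cc(OCOC)c1C(=O)CCC=C(C)C | intermediate
5 | diethyl oxalate | CCOC(=O)C(=O)OCC | starting material
6 | ethyl 3-[4-methoxy-2,6-bis(methoxymethoxy)benzoyl]-6-methyl-2-oxohept-5-enoate (racemic, largely enolised; not isolated) | CCOC(=O)C(=O)C(CC=C(C)C)C(=O)c1c(OCOC)cc(OC)cc1OCOC | intermediate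
7 | ethyl 5-hydroxy-7-methoxy-3-(3-methylbut-2-en-1-yl)-4-oxo-4H-chromene-2-carboxylate | CCOC(=O)c1oc2cc(OC)cc(O)c2c(=O)c1CC=C(C)C | intermediate
8 | 5-hydroxy-2-(hydroxymethyl)-7-methoxy-3-(3-methylbut-2-en-1-yl)-4H-chromen-4-one | OCc1oc2cc(OC)cc(O)c2c(=O)c1CC=C(C)C | intermediate
9 | 5-hydroxy-7-methoxy-3-(3-methylbut-2-en-1-yl)-4-oxo-4H-chromene-2-carbaldehyde | O=Cc1oc2cc(OC)cc(O)c2c(=O)c1CC=C(C)C | intermediate
10 | 2-ethynyl-5-hydroxy-7-methoxy-3-(3-methylbut-2-en-1-yl)-4H-chromen-4-one | C#Cc1oc2cc(OC)cc(O)c2c(=O)c1CC=C(C)C | intermediate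
11 | methyl acetoacetate | COC(=O)CC(C)=O | starting material
12 | methyl 3-[(trimethylsilyl)oxy]but-2-enoate | COC(=O)C=C(C)O[Si](C)(C)C | intermediate
13 | 1-methoxy-1,3-bis[(trimethylsilyl)oxy]buta-1,3-diene | COC(O[Si](C)(C)C)=CC(=C)O[Si](C)(C)C | intermediate
14 | 5-hydroxy-7-methoxy-2-{6-methoxy-4,6-bis[(trimethylsilyl)oxy]cyclohexa-1,4-dien-1-yl}-3-(3-methylbut-2-en-1-yl)-4H-chromen-4-one (racemic; not isolated) | COc1cc(O)c2c(=O)c(CC=C(C)C)c(C3=CCC(O[Si](C)(C)C)=CC3(OC)O[Si](C)(C)C)oc2c1 | intermediate
15 | 5-hydroxy-2-{2-hydroxy-4-[(trimethylsilyl)oxy]phenyl}-7-methoxy-3-(3-methylbut-2-en-1-yl)-4H-chromen-4-one (not isolated) | COc1cc(O)c2c(=O)c(CC=C(C)C)c(-c3ccc(O[Si](C)(C)C)cc3O)oc2c1 | intermediate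
16 | 2-(2,4-dihydroxyphenyl)-5-hydroxy-7-methoxy-3-(3-methylbut-2-en-1-yl)-4H-chromen-4-one (achiral) | COc1cc(O)c2c(=O)c(CC=C(C)C)c(-c3ccc(O)cc3O)oc2c1 | target

**Step count**

Total: 9 steps. Longest linear sequence: 7 steps (1, 2, 3, 4, 5, 6, 9); steps 7 and 8 make the diene in a side branch.

**Steps most likely to fail**

Step 9. The vinylogous activation of the alkyne may be too weak, so that thermal decay and silyl migration of the diene outrun the cycloaddition, or the C2' ketal may collapse the wrong way and leave a 2'-methyl ether. The fallback builds the B ring from a bought arene by known flavone chemistry; it sets out from 4 and comes back at 16. 2,4-Dihydroxybenzaldehyde is allylated (allyl bromide, K2CO3, DMF) to 2,4-bis(prop-2-en-1-yloxy)benzaldehyde F1. The lithium enolate of 4 (LDA, THF, −78 °C) is added to it to give the aldol 3-[2,4-bis(prop-2-en-1-yloxy)phenyl]-3-hydroxy-1-[4-methoxy-2,6-bis(methoxymethoxy)phenyl]-2-(3-methylbut-2-en-1-yl)propan-1-one F2 as a diastereomer mixture. Dess–Martin oxidation gives the 1,3-diketone 1-[2,4-bis(prop-2-en-1-yloxy)phenyl]-3-[4-methoxy-2,6-bis(methoxymethoxy)phenyl]-2-(3-methylbut-2-en-1-yl)propane-1,3-dione F3. Aqueous HCl in MeOH at 50 °C removes the MOM groups and cyclodehydrates to 2-[2,4-bis(prop-2-en-1-yloxy)phenyl]-5-hydroxy-7-methoxy-3-(3-methylbut-2-en-1-yl)-4H-chromen-4-one F4; only the A-ring hydroxyls are free, so only one closure is possible. Pd(PPh3)4 with morpholine in THF removes the allyl ethers and gives 16.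

Step 6. Methanol or methoxide may add in conjugate fashion to the newly formed, Michael-accepting ethynyl group, or open the pyranone. The fallback brings the alkyne in already formed and silyl-capped; it sets out from 4 and comes back at 10, bypassing 7, 8 and 9. The lithium enolate of 4 is added to commercial 3-[tri(propan-2-yl)silyl]prop-2-ynal to give 3-hydroxy-1-[4-methoxy-2,6-bis(methoxymethoxy)phenyl]-2-(3-methylbut-2-en-1-yl)-5-[tri(propan-2-yl)silyl]pent-4-yn-1-one F5. Dess–Martin oxidation gives 1-[4-methoxy-2,6-bis(methoxymethoxy)phenyl]-2-(3-methylbut-2-en-1-yl)-5-[tri(propan-2-yl)silyl]pent-4-yne-1,3-dione F6. Aqueous HCl in THF–MeOH removes the MOM groups and closes the pyranone to 5-hydroxy-7-methoxy-3-(3-methylbut-2-en-1-yl)-2-{[tri(propan-2-yl)silyl]ethynyl}-4H-chromen-4-one F7; the bulky silyl group shields the alkyne terminus from the enol oxygen, so the phenol closes on the carbonyl. TBAF buffered with AcOH in THF at 0 °C then gives 10.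

Step 2. Proton exchange between the product ketone and unreacted enolate may lead to double prenylation. The fallback alkylates a β-keto ester instead; it sets out from 2 and comes back at 4. Claisen condensation of 2 with diethyl carbonate (NaH, THF, reflux) gives ethyl 3-[4-methoxy-2,6-bis(methoxymethoxy)phenyl]-3-oxopropanoate F8. C-Alkylation with 3 (K2CO3, acetone) gives ethyl 2-[4-methoxy-2,6-bis(methoxymethoxy)benzoyl]-5-methylhex-4-enoate F9. Saponification (LiOH, THF–H2O), careful acidification to pH 4–5 and gentle warming decarboxylate the β-keto acid to 4 with the MOM ethers intact.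

**Further compounds**

F1 | step 9 | 2,4-bis(prop-2-en-1-yloxy)benzaldehyde | C=CCOc1ccc(C=O)c(OCC=C)c1
F2 | step 9 | 3-[2,4-bis(prop-2-en-1-yloxy)phenyl]-3-hydroxy-1-[4-methoxy-2,6-bis(methoxymethoxy)phenyl]-2-(3-methylbut-2-en-1-yl)propan-1-one (diastereomer mixture) | COCOc1cc(OC)cc(OCOC)c1C(=O)C(CC=C(C)C)C(O)c1ccc(OCC=C)cc1OCC=C
F3 | step 9 | 1-[2,4-bis(prop-2-en-1-yloxy)phenyl]-3-[4-methoxy-2,6-bis(methoxymethoxy)phenyl]-2-(3-methylbut-2-en-1-yl)propane-1,3-dione | COCOc1cc(OC)cc(OCOC)c1C(=O)C(CC=C(C)C)C(=O)c1ccc(OCC=C)cc1OCC=C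
F4 | step 9 | 2-[2,4-bis(prop-2-en-1-yloxy)phenyl]-5-hydroxy-7-methoxy-3-(3-methylbut-2-en-1-yl)-4H-chromen-4-one | COc1cc(O)c2c(=O)c(CC=C(C)C)c(-c3ccc(OCC=C)cc3OCC=C)oc2c1
F5 | step 6 | 3-hydroxy-1-[4-methoxy-2,6-bis(methoxymethoxy)phenyl]-2-(3-methylbut-2-en-1-yl)-5-[tri(propan-2-yl)silyl]pent-4-yn-1-one (diastereomer mixture) | COCOc1cc(OC)cc(OCOC)c1C(=O)C(CC=C(C)C)C(O)C#C[Si](C(C)C)(C(C)C)C(C)C
F6 | step 6 | 1-[4-methoxy-2,6-bis(methoxymethoxy)phenyl]-2-(3-methylbut-2-en-1-yl)-5-[tri(propan-2-yl)silyl]pent-4-yne-1,3-dione | COCOc1cc(OC)cc(OCOC)c1C(=O)C(CC=C(C)C)C(=O)C#C[Si](C(C)C)(C(C)C)C(C)C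
F7 | step 6 | 5-hydroxy-7-methoxy-3-(3-methylbut-2-en-1-yl)-2-{[tri(propan-2-yl)silyl]ethynyl}-4H-chromen-4-one | COc1cc(O)c2c(=O)c(CC=C(C)C)c(C#C[Si](C(C)C)(C(C)C)C(C)C)oc2c1
F8 | step 2 | ethyl 3-[4-methoxy-2,6-bis(methoxymethoxy)phenyl]-3-oxopropanoate | CCOC(=O)CC(=O)c1c(OCOC)cc(OC)cc1OCOC
F9 | step 2 | ethyl 2-[4-methoxy-2,6-bis(methoxymethoxy)benzoyl]-5-methylhex-4-enoate (racemic) | CCOC(=O)C(CC=C(C)C)C(=O)c1c(OCOC)cc(OC)cc1OCOC
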